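**The clock.** The constants of this flask are not given, so I reckon from the curves.

| flask | L | J | E | Q | remark | time |
|---|---|---|---|---|---|---|
| ash | 1.5 M | 1.95 M | 2.1 mM | 38 mM | run made earlier |  |
| cedar | 1.5 M | 0.97 M | 2.1 mM | 38 mM | run made earlier |  |
| alder | 1.5 M | 1.5 M | 2.1 mM | 38 mM | run made earlier |  |
| larch | 1.5 M | 1.95 M | 2.1 mM | 76 mM | run made earlier |  |
| green | 1.5 M | 1.95 M | 2.1 mM | 38 mM | a closed flask charged with all of it at once and left for 80 min | 80 min |
| amber | 1.5 M | 1.95 M | 2.1 mM | 38 mM | one stirred flow tank at steady state, fed with the mixture as stated, mean residence time 80 min |  |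
| violet | 1.5 M | 1.95 M (fed, over 64.0 min) | 2.1 mM | 38 mM | all but J at the start; J goes in evenly over 64.0 min, the run ends at 80 min | 80 min |
| grey | 1.5 M (fed, over 64.0 min) | 1.95 M | 2.1 mM | 38 mM | a stirred flask in which L is dosed at a steady rate over 64.0 min without added volume, worked up at 80 min | 80 min |

- ash (time / min: X / %, Z / %, L / %): 6.00: 15, 1, 83; 15.0: 28, 0, 70; 20.0: 36, 1, 61; 30.0: 45, 4, 53; 40.0: 56, 2, 40; 50.0: 59, 6, 36
- cedar (time / min: X / %, Z / %, L / %): 12.0: 25, 3, 73; 25.0: 41, 3, 56; 30.0: 49, 1, 50; 50.0: 63, 4, 36; 60.0: 67, 4, 28; 80.0: 72, 6, 22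
- alder (time / min: X / %, Z / %, L / %): 12.0: 24, 4, 74; 25.0: 42, 0, 55; 30.0: 47, 1, 46; 50.0: 62, 5, 31; 60.0: 67, 6, 26; 80.0: 69, 9, 22
- larch (time / min: X / %, Z / %, L / %): 6.00: 15, 0, 85; 12.0: 29, 4, 76; 25.0: 37, 5, 51; 40.0: 53, 7, 40; 80.0: 68, 9, 22

(standard deviation of a reading: 2 percentage points)

- the stated concentrations are those of everything mixed, before any reaction; amounts are the same in each set-up
- what may be going on: L + E <-> E + X; Q + X <-> D; J + D <-> Q + Z; 2 J -> G
- the feed brings no volume worth counting
- the earlier runs were made in a closed, stirred flask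

* order of the set-ups by the amount of X at the outlet or at the end, in percent of the L put in, highest first (green / amber / violet / grey)
* amount of X at the outlet or at the end, in percent of the L put in, green
* amount of X at the outlet or at the end, in percent of the L put in, amber
* amount of X at the outlet or at the end, in percent of the L put in, violet
* amount of X at the outlet or at the end, in percent of the L put in, grey

At 80 min, cedar, alder and larch show L at 22%, 22% and 22%, though J runs from 0.97 M to 1.95 M and Q from 38 mM to 76 mM. So I read L's fall as a clock that these changes of J and Q leave alone. E stands at 2.1 mM in these runs, so I assume that the clock goes with E, and I take each drop of L to age on its own, as in a pseudo-first-order step with E constant. X is then what L has lost, less Z and D, and the charge of Q holds D to 2.53% of the L charged.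

**Two drops.** In grey, the first drop of L ages 80 min, as in green, and cedar at that time reads L 22%. The last drop ages 16.0 min, and ash at 15.0 min reads L 70%. Their average, the chord, is 46.0%.

**Mean age.** The mean age of L is the average time L has spent with E, scaled by the strength of E against ash. In grey it is 48.0 min. Ash at 50.0 min reads L 36%, lower than the chord, so I read the curve as hollow. The true average lies between the two. Weighing the curve as a parabola gives L 39.3%. With Z at ash's reading of 6%, and D left aside, I expect X near 54.7% in grey.

**The others.** Green and violet both give L the age 80 min, so I put both near the X readings of cedar and larch at that time, 72% and 68%. Amber's ages spread from zero upward, and a hollow curve charges for spread, so I set amber last, less firmly.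

**Result.** The forecast gave violet > green > grey > amber, with green 69%, amber 51%, violet 70% and grey 56%, saying of grey that “dosing lowers the mean age of L”. The flask gives green > violet > grey > amber: green 69.8%, amber 53.0%, violet 66.7%, grey 58.0%. Grey ends with L at 37.8%, against the 39.3% I reckoned, and lower than the chord. At the end of its feed, grey's mean age is 32.0 min. Ash at 30.0 min reads L 53%. Grey at 64.0 min, when that feed ends, holds L 52.2%.

    L + E ⇌ E + X (K = 5.10, k = 750 M⁻¹ h⁻¹)
    Q + X ⇌ D (K = 0.0250 M⁻¹, k = 260 M⁻¹ h⁻¹)
    J + D ⇌ Q + Z (K = 13.0, k = 350 M⁻¹ h⁻¹)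
    2 J → G (k = 0.630 M⁻¹ h⁻¹)

**Second flask.** Green with E at 5.3 × 10⁻⁴ M scales the age 80 min to 20.2 min, against 48.0 min in grey, so ash at 20.0 min promises L 61% and X 36%. The flask gives L 60.6% and X 36.0%.

(The readings stem from a simulated flask with made-up constants.)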